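**Strategy.** The route rests on closing ring B through the C8–C9 bond (labdane numbering). The exocyclic C8=C17 methylene of ring B lies next to C9, whose side chain starts with the C11 methylene. A C8 vinyl radical adding 6-exo to a C9=C11 enoyl thioester therefore builds the methylene, the C9 stereocentre and the C11–C12 handle in one operation. The precursor is a ring A cyclohexane carrying C4 (Me, CO2Me), a C5 arm CH(OAc)CH2C(Br)=CH2 and a C10 (Me) (E)-CH=CH–COSEt arm, the arms trans. Ring A is made by an asymmetric Robinson annulation followed by vinyl cuprate addition and enol ether alkylation, each anti to its neighbour.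

Key step: step 11

Assumption: methyl 2-formylpropanoate 1 is bought as such (its stereocentre is labile and irrelevant); atoms are referred to by labdane numbers.

Step 1
Reactants: 1 methyl 2-formylpropanoate; 2 pent-1-en-3-one
Product: 4 methyl (1S)-1,3-dimethyl-4-oxocyclohex-2-ene-1-carboxylate, via methyl (2S)-2-formyl-2-methyl-5-oxoheptanoate 3 (not isolated)
Conditions: 9-O-(phenanthren-9-yl)cupreine or 9-O-(phenanthren-9-yl)cupreidine (C33H30N2O2, 10 mol%, one pseudoenantiomer), PhMe, −20 °C; then TsOH·H2O (30 mol%), reflux, azeotropic removal of water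
Reagents that add atoms: none
Why: An organocatalytic Michael addition of the acidic 2-formyl ester (a 2-substituted 1,3-dicarbonyl donor) to the vinyl ketone under bifunctional cinchona catalysis should set the C4 quaternary centre as (S), the catalyst being whichever pseudoenantiomeric ether delivers this sense of induction, and acid-catalysed aldol condensation of 3 through the only enolisable carbon that can reach the aldehyde in a six-membered ring completes a Robinson annulation without touching that centre.

Step 2
Reactants: 4 methyl (1S)-1,3-dimethyl-4-oxocyclohex-2-ene-1-carboxylate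
Product: 5 methyl (1S,2S)-2-ethenyl-1,3-dimethyl-4-[(trimethylsilyl)oxy]cyclohex-3-ene-1-carboxylate
Conditions: CH2=CHMgBr (2.5 equiv), CuBr·SMe2 (15 mol%), Me3SiCl (3 equiv), DMPU (3 equiv), THF, −78 → −30 °C; Et3N, aq. NaHCO3
Reagents that add atoms: vinylmagnesium bromide, C=C[Mg]Br; chlorotrimethylsilane, C[Si](C)(C)Cl
Why: Copper-catalysed 1,4-addition of the Grignard reagent, accelerated by the chlorosilane, should place the vinyl group (future C6) on C5 anti to the pseudoaxial ester of the neighbouring quaternary carbon, so that C6 is trans to CO2Me, and the enolate is trapped as the regiodefined silyl enol ether, any minor facial isomer being removed by chromatography after the next step.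

Step 3
Reactants: 5 methyl (1S,2S)-2-ethenyl-1,3-dimethyl-4-[(trimethylsilyl)oxy]cyclohex-3-ene-1-carboxylate
Product: 6 methyl (1S,2S,3R)-3-(dimethoxymethyl)-2-ethenyl-1,3-dimethyl-4-oxocyclohexane-1-carboxylate
Conditions: HC(OMe)3 (3 equiv), Me3SiOTf (10 mol%), CH2Cl2, −78 → −40 °C
Reagents that add atoms: trimethyl orthoformate, COC(OC)OC
Why: Mukaiyama-type alkylation of the silyl enol ether by the dimethoxycarbenium ion should form the C10 quaternary centre by axial attack anti to the pseudoaxial C5 vinyl group, so the masked formyl carbon C9 enters trans to C6 and cis to the C4 ester, the small electrophile tolerating the crowded site.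

Step 4
Reactants: 6 methyl (1S,2S,3R)-3-(dimethoxymethyl)-2-ethenyl-1,3-dimethyl-4-oxocyclohexane-1-carboxylate
Product: 7 methyl (1S,2S,3S)-3-(dimethoxymethyl)-2-ethenyl-1,3-dimethyl-4-{2-[(4-methylphenyl)sulfonyl]hydrazinylidene}cyclohexane-1-carboxylate
Conditions: TsNHNH2 (1.5 equiv), MeOH, 60 °C, no acid added
Reagents that add atoms: 4-methylbenzenesulfonohydrazide, Cc1ccc(cc1)S(=O)(=O)NN
Why: Condensation of the ketone with the sulfonyl hydrazide under neutral conditions should give the tosylhydrazone while the dimethyl acetal, which needs acid to ionise, stays intact, and the derivative is expected to be crystalline so that enantiomeric purity can be raised by recrystallisation.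

Step 5
Reactants: 7 methyl (1S,2S,3S)-3-(dimethoxymethyl)-2-ethenyl-1,3-dimethyl-4-{2-[(4-methylphenyl)sulfonyl]hydrazinylidene}cyclohexane-1-carboxylate
Product: 8 methyl (1S,2S,3R)-3-(dimethoxymethyl)-2-ethenyl-1,3-dimethylcyclohexane-1-carboxylate
Conditions: catecholborane (3 equiv), CHCl3, 0 °C → rt; then NaOAc·3H2O (5 equiv), 60 °C
Reagents that add atoms: none
Why: Hydroboration of the C=N bond and acetate-induced loss of sulfinate and N2 from the diazene (reductive deoxygenation of a tosylhydrazone) should turn the former carbonyl carbon C1 into CH2 under conditions that leave ester, acetal and vinyl group alone and touch no stereocentre.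

Step 6
Reactants: 8 methyl (1S,2S,3R)-3-(dimethoxymethyl)-2-ethenyl-1,3-dimethylcyclohexane-1-carboxylate
Product: 9 methyl (1S,2S,3R)-3-(dimethoxymethyl)-2-formyl-1,3-dimethylcyclohexane-1-carboxylate
Conditions: O3, CH2Cl2, −78 °C, stopped at the first excess of ozone; then PPh3 (1.5 equiv), −78 °C → rt
Reagents that add atoms: ozone, [O-][O+]=O
Why: Ozonolysis with reductive work-up should cleave the only alkene to the C6 aldehyde under neutral conditions, so that the C5 stereocentre, now next to a carbonyl but flanked by two quaternary carbons, does not epimerise.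

Step 7
Reactants: 9 methyl (1S,2S,3R)-3-(dimethoxymethyl)-2-formyl-1,3-dimethylcyclohexane-1-carboxylate; 10 2,3-dibromoprop-1-ene
Product: 11 methyl (1S,2S,3R)-2-[(1R)-3-bromo-1-hydroxybut-3-en-1-yl]-3-(dimethoxymethyl)-1,3-dimethylcyclohexane-1-carboxylate
Conditions: CrCl2 (3 equiv), 10 (1.5 equiv), THF, 0 °C → rt; water
Reagents that add atoms: none
Why: In this Nozaki–Hiyama allylation divalent chromium should insert into the allylic C–Br bond of 10 in preference to the vinylic one, the 2-bromoallylchromium species should add to the aldehyde without disturbing the acetal, and Felkin–Anh control with C10 (bearing the bulky dimethoxymethyl group) anti to the nucleophile and the ester-bearing C4 as the medium group should give the (6R)-alcohol.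

Step 8
Reactants: 11 methyl (1S,2S,3R)-2-[(1R)-3-bromo-1-hydroxybut-3-en-1-yl]-3-(dimethoxymethyl)-1,3-dimethylcyclohexane-1-carboxylate
Product: 12 methyl (1S,2S,3R)-2-[(1R)-1-(acetyloxy)-3-bromobut-3-en-1-yl]-3-(dimethoxymethyl)-1,3-dimethylcyclohexane-1-carboxylate
Conditions: Ac2O (3 equiv), 4-(dimethylamino)pyridine (0.2 equiv), pyridine, CH2Cl2, rt
Reagents that add atoms: acetic anhydride, CC(=O)OC(C)=O
Why: Nucleophile-catalysed acylation should esterify the hindered secondary alcohol before it can lactonise onto the neighbouring methyl ester and installs the C6 acetate of the target.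

Step 9
Reactants: 12 methyl (1S,2S,3R)-2-[(1R)-1-(acetyloxy)-3-bromobut-3-en-1-yl]-3-(dimethoxymethyl)-1,3-dimethylcyclohexane-1-carboxylate
Product: 13 methyl (1S,2S,3R)-2-[(1R)-1-(acetyloxy)-3-bromobut-3-en-1-yl]-3-formyl-1,3-dimethylcyclohexane-1-carboxylate
Conditions: CF3CO2H/H2O (1:1), CHCl3, 0 °C
Reagents that add atoms: water, O
Why: Acid-catalysed acetal hydrolysis should free the C9 aldehyde, which has no α-hydrogen and cannot epimerise, while acetate, methyl ester and vinyl bromide withstand brief contact with cold aqueous acid.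

Step 10
Reactants: 13 methyl (1S,2S,3R)-2-[(1R)-1-(acetyloxy)-3-bromobut-3-en-1-yl]-3-formyl-1,3-dimethylcyclohexane-1-carboxylate
Product: 14 methyl (1S,2S,3S)-2-[(1R)-1-(acetyloxy)-3-bromobut-3-en-1-yl]-3-[(1E)-3-(ethylsulfanyl)-3-oxoprop-1-en-1-yl]-1,3-dimethylcyclohexane-1-carboxylate
Conditions: Ph3P=C=C=O (1.5 equiv), EtSH (1.4 equiv), PhMe, rt; then 13, 90 °C
Reagents that add atoms: (triphenylphosphoranylidene)ketene, O=C=C=P(c1ccccc1)(c1ccccc1)c1ccccc1; ethanethiol, CCS
Why: Addition of the thiol to the cumulated ylide gives the stabilised thioester ylide in the flask, and its Wittig reaction with the neopentyl-type aldehyde on heating should give the (E)-enoyl thioester, the thiol being used in deficit so that none remains to add to the product.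

Step 11
Reactants: 14 methyl (1S,2S,3S)-2-[(1R)-1-(acetyloxy)-3-bromobut-3-en-1-yl]-3-[(1E)-3-(ethylsulfanyl)-3-oxoprop-1-en-1-yl]-1,3-dimethylcyclohexane-1-carboxylate
Product: 15 methyl (1S,4aS,5R,8R,8aS)-8-(acetyloxy)-5-[2-(ethylsulfanyl)-2-oxoethyl]-1,4a-dimethyl-6-methylidenedecahydronaphthalene-1-carboxylate
Conditions: Bu3SnH (1.3 equiv) and 2,2'-azobis(2-methylpropanenitrile) (0.2 equiv) in PhH added over 6 h to 14 (0.005 mol/L) in PhH, 80 °C
Reagents that add atoms: none
Why: The stannyl radical abstracts bromine from C8, the σ-vinyl radical adds to C9 (the β-carbon of the enoyl thioester) and the C11 radical takes hydrogen from Bu3SnH to carry the chain, a tin hydride vinyl radical cyclisation onto an electron-poor alkene. Ring B closes in the 6-exo-trig mode with C8=C17 already in place, so no double-bond isomer can arise. The new C9 centre (R) is set by a chair-like transition structure with the C6 acetate and the C9=C11 acceptor pseudo-equatorial and C20 axial, which leaves H9 axial and the C11 arm equatorial, cis to C20. The step needs 6-exo over 7-endo closure and cyclisation over direct reduction: attack at the acceptor β-carbon is polarity-matched, the trans-diequatorial arms on ring A hold C8 near C9, and slow addition keeps the stannane concentration low. Because C4 and C10 are quaternary no hydrogen is placed for 1,5-transfer to C8, and acetate, methyl ester and S-ethyl thioester are inert to stannyl radicals.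

Step 12
Reactants: 15 methyl (1S,4aS,5R,8R,8aS)-8-(acetyloxy)-5-[2-(ethylsulfanyl)-2-oxoethyl]-1,4a-dimethyl-6-methylidenedecahydronaphthalene-1-carboxylate
Product: 16 methyl (1S,4aS,5R,8R,8aS)-8-(acetyloxy)-1,4a-dimethyl-6-methylidene-5-(2-oxoethyl)decahydronaphthalene-1-carboxylate
Conditions: Et3SiH (3 equiv), 10% Pd/C (5 mol% Pd), acetone, rt, short reaction time
Reagents that add atoms: none
Why: In this Fukuyama reduction the thioester C–S bond adds to palladium and the silane delivers hydride to give the C12 aldehyde, which should spare the acetate, the hindered methyl ester and, in an aprotic solvent, the 1,1-disubstituted alkene.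

Step 13
Reactants: 16 methyl (1S,4aS,5R,8R,8aS)-8-(acetyloxy)-1,4a-dimethyl-6-methylidene-5-(2-oxoethyl)decahydronaphthalene-1-carboxylate
Product: 17 methyl (1S,4aS,5R,8R,8aS)-8-(acetyloxy)-1,4a-dimethyl-5-[(2E)-3-methyl-4-oxobut-2-en-1-yl]-6-methylidenedecahydronaphthalene-1-carboxylate
Conditions: Ph3P=C(CH3)CHO (1.3 equiv), PhMe, 80 °C
Reagents that add atoms: 2-(triphenylphosphoranylidene)propanal, CC(C=O)=P(c1ccccc1)(c1ccccc1)c1ccccc1
Why: Wittig olefination with the stabilised formyl ylide is (E)-selective and should stop after one homologation because the 2-methyl enal formed is far less electrophilic than the starting aldehyde.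

Step 14
Reactants: 17 methyl (1S,4aS,5R,8R,8aS)-8-(acetyloxy)-1,4a-dimethyl-5-[(2E)-3-methyl-4-oxobut-2-en-1-yl]-6-methylidenedecahydronaphthalene-1-carboxylate
Product: 18 methyl (1S,4aS,5R,8R,8aS)-8-(acetyloxy)-1,4a-dimethyl-6-methylidene-5-[(2E)-3-methylpenta-2,4-dien-1-yl]decahydronaphthalene-1-carboxylate
Conditions: Ph3PCH3Br (1.5 equiv), KN(SiMe3)2 (1.4 equiv), THF, 0 °C; then 17, −78 → 0 °C
Reagents that add atoms: methyltriphenylphosphonium bromide, C[P+](c1ccccc1)(c1ccccc1)c1ccccc1.[Br-]
Why: Wittig methylenation with the non-stabilised ylide should convert the enal carbonyl into the terminal alkene by 1,2-addition at low temperature without touching the esters or the trisubstituted alkene geometry, which completes the (12E)-diene.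

**Compound list**

1 | methyl 2-formylpropanoate (methyl 2-methyl-3-oxopropanoate) | COC(=O)C(C)C=O | starting material
2 | pent-1-en-3-one | CCC(=O)C=C | starting material
3 | methyl (2S)-2-formyl-2-methyl-5-oxoheptanoate | CCC(=O)CC[C@](C)(C(=O)OC)C=O | intermediate
4 | methyl (1S)-1,3-dimethyl-4-oxocyclohex-2-ene-1-carboxylate | O=C1CC[C@](C)(C(=O)OC)C=C1C | intermediate
5 | methyl (1S,2S)-2-ethenyl-1,3-dimethyl-4-[(trimethylsilyl)oxy]cyclohex-3-ene-1-carboxylate | C=C[C@H]1C(C)=C(O[Si](C)(C)C)CC[C@]1(C)C(=O)OC | intermediate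
6 | methyl (1S,2S,3R)-3-(dimethoxymethyl)-2-ethenyl-1,3-dimethyl-4-oxocyclohexane-1-carboxylate | C=C[C@H]1[C@@](C(OC)OC)(C)C(=O)CC[C@]1(C)C(=O)OC | intermediate
7 | methyl (1S,2S,3S)-3-(dimethoxymethyl)-2-ethenyl-1,3-dimethyl-4-{2-[(4-methylphenyl)sulfonyl]hydrazinylidene}cyclohexane-1-carboxylate | C=C[C@H]1[C@@](C(OC)OC)(C)C(=NNS(=O)(=O)c2ccc(C)cc2)CC[C@]1(C)C(=O)OC | intermediate
8 | methyl (1S,2S,3R)-3-(dimethoxymethyl)-2-ethenyl-1,3-dimethylcyclohexane-1-carboxylate | C=C[C@H]1[C@@](C(OC)OC)(C)CCC[C@]1(C)C(=O)OC | intermediate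
9 | methyl (1S,2S,3R)-3-(dimethoxymethyl)-2-formyl-1,3-dimethylcyclohexane-1-carboxylate | O=C[C@H]1[C@@](C(OC)OC)(C)CCC[C@]1(C)C(=O)OC | intermediate
10 | 2,3-dibromoprop-1-ene | C=C(Br)CBr | starting material
11 | methyl (1S,2S,3R)-2-[(1R)-3-bromo-1-hydroxybut-3-en-1-yl]-3-(dimethoxymethyl)-1,3-dimethylcyclohexane-1-carboxylate | C=C(Br)C[C@@H](O)[C@H]1[C@@](C(OC)OC)(C)CCC[C@]1(C)C(=O)OC | intermediate
12 | methyl (1S,2S,3R)-2-[(1R)-1-(acetyloxy)-3-bromobut-3-en-1-yl]-3-(dimethoxymethyl)-1,3-dimethylcyclohexane-1-carboxylate | C=C(Br)C[C@@H](OC(C)=O)[C@H]1[C@@](C(OC)OC)(C)CCC[C@]1(C)C(=O)OC | intermediate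
13 | methyl (1S,2S,3R)-2-[(1R)-1-(acetyloxy)-3-bromobut-3-en-1-yl]-3-formyl-1,3-dimethylcyclohexane-1-carboxylate | C=C(Br)C[C@@H](OC(C)=O)[C@H]1[C@@](C=O)(C)CCC[C@]1(C)C(=O)OC | intermediate
14 | methyl (1S,2S,3S)-2-[(1R)-1-(acetyloxy)-3-bromobut-3-en-1-yl]-3-[(1E)-3-(ethylsulfanyl)-3-oxoprop-1-en-1-yl]-1,3-dimethylcyclohexane-1-carboxylate | C=C(Br)C[C@@H](OC(C)=O)[C@H]1[C@@](/C=C/C(=O)SCC)(C)CCC[C@]1(C)C(=O)OC | intermediate
15 | methyl (1S,4aS,5R,8R,8aS)-8-(acetyloxy)-5-[2-(ethylsulfanyl)-2-oxoethyl]-1,4a-dimethyl-6-methylidenedecahydronaphthalene-1-carboxylate | CCSC(=O)C[C@@H]1C(=C)C[C@@H](OC(C)=O)[C@H]2[C@@]1(C)CCC[C@]2(C)C(=O)OC | intermediate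
16 | methyl (1S,4aS,5R,8R,8aS)-8-(acetyloxy)-1,4a-dimethyl-6-methylidene-5-(2-oxoethyl)decahydronaphthalene-1-carboxylate | O=CC[C@@H]1C(=C)C[C@@H](OC(C)=O)[C@H]2[C@@]1(C)CCC[C@]2(C)C(=O)OC | intermediate
17 | methyl (1S,4aS,5R,8R,8aS)-8-(acetyloxy)-1,4a-dimethyl-5-[(2E)-3-methyl-4-oxobut-2-en-1-yl]-6-methylidenedecahydronaphthalene-1-carboxylate | O=C/C(C)=C/C[C@@H]1C(=C)C[C@@H](OC(C)=O)[C@H]2[C@@]1(C)CCC[C@]2(C)C(=O)OC | intermediate
18 | methyl (1S,4aS,5R,8R,8aS)-8-(acetyloxy)-1,4a-dimethyl-6-methylidene-5-[(2E)-3-methylpenta-2,4-dien-1-yl]decahydronaphthalene-1-carboxylate | C=C/C(C)=C/C[C@@H]1C(=C)C[C@@H](OC(C)=O)[C@H]2[C@@]1(C)CCC[C@]2(C)C(=O)OC | target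

**Step count.** Total: 14 steps. Longest linear sequence: 14 steps (1 and 2 to 18).

**Steps most likely to fail**

Step 11. The C8 vinyl radical may take hydrogen from the stannane before it closes the ring, or closure through a boat-like arrangement may erode the configuration at C9. The fallback replaces the radical by a two-electron carbopalladation and sets out from aldehyde 13. Wittig reaction with (triphenylphosphoranylidene)acetaldehyde (PhMe, 80 °C) should give the (E)-enal methyl (1S,2S,3S)-2-[(1R)-1-(acetyloxy)-3-bromobut-3-en-1-yl]-1,3-dimethyl-3-[(1E)-3-oxoprop-1-en-1-yl]cyclohexane-1-carboxylate F1. A reductive Heck cyclisation (Pd(OAc)2, PPh3, HCO2Na, Et4NCl, DMF, 80 °C) then lets the vinylpalladium species formed at C8 add syn across C9=C11, and formate delivers the hydride. This forms the same C8–C9 bond and gives aldehyde 16 directly, where the route is rejoined.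

Step 7. Facial discrimination at the C6 aldehyde may be poor, because the two quaternary carbons flanking C5 differ only in their equatorial substituent. The fallback sets out from alcohol 11 as obtained, whatever its composition at C6. Dess–Martin oxidation (NaHCO3, CH2Cl2) should give the ketone methyl (1S,2S,3R)-2-(3-bromobut-3-enoyl)-3-(dimethoxymethyl)-1,3-dimethylcyclohexane-1-carboxylate F2. Corey–Bakshi–Shibata reduction with (3aS)-1-methyl-3,3-diphenyltetrahydro-1H,3H-pyrrolo[1,2-c][1,3,2]oxazaborole (20 mol%) and BH3·SMe2 in THF at −30 °C treats the ring carbon as the large group and should return the (6R)-alcohol under reagent control. The route is rejoined at 11.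

Step 1. Enantiofacial control in the Michael addition may be insufficient, since a 2-formyl ester is a less studied donor for this catalyst class than a 3-keto ester. The fallback uses a stoichiometric chiral amine and sets out from 1. Condensation with (1S)-1-phenylethan-1-amine (PhMe, azeotropic removal of water) should give the enamino ester methyl 2-methyl-3-{[(1S)-1-phenylethyl]amino}prop-2-enoate F3. Its thermal Michael addition to 2 (THF, 60 °C) should occur on the face away from the phenyl group and give the imine methyl (2S)-2-methyl-5-oxo-2-({[(1S)-1-phenylethyl]imino}methyl)heptanoate F4. Hydrolysis with aqueous AcOH releases keto aldehyde 3, which is cyclised as in step 1. The (1R)-amine is taken if the sense of induction requires it. The route is rejoined at 3.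

**Further compounds**

F1 | step 11 | methyl (1S,2S,3S)-2-[(1R)-1-(acetyloxy)-3-bromobut-3-en-1-yl]-1,3-dimethyl-3-[(1E)-3-oxoprop-1-en-1-yl]cyclohexane-1-carboxylate | C=C(Br)C[C@@H](OC(C)=O)[C@H]1[C@@](/C=C/C=O)(C)CCC[C@]1(C)C(=O)OC
F2 | step 7 | methyl (1S,2S,3R)-2-(3-bromobut-3-enoyl)-3-(dimethoxymethyl)-1,3-dimethylcyclohexane-1-carboxylate | C=C(Br)CC(=O)[C@H]1[C@@](C(OC)OC)(C)CCC[C@]1(C)C(=O)OC
F3 | step 1 | methyl 2-methyl-3-{[(1S)-1-phenylethyl]amino}prop-2-enoate | COC(=O)C(C)=CN[C@@H](C)c1ccccc1
F4 | step 1 | methyl (2S)-2-methyl-5-oxo-2-({[(1S)-1-phenylethyl]imino}methyl)heptanoate | CCC(=O)CC[C@](C)(C(=O)OC)C=N[C@@H](C)c1ccccc1
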